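The constants were set for the occasion.

Which way of charging Sub and Ptn ends with the most Sid2? Sid2 is built from Sub.Ptn and a further Sub, so the first thing to reckon is how much Ptn ever becomes Sub.Ptn.

| flask | Sub | Ptn | Ptn2 | time | remark |
|---|---|---|---|---|---|
| south-east | 0.050 M | 0.0600 M (fed, over 4.0 d) | 0.100 M | 10 d | all else is in the flask from the start; the feed brings no volume worth counting |
| west | 0.050 M (fed, over 4.0 d) | 0.0600 M | 0.100 M | 10 d | all else is in the flask from the start; the feed brings no volume worth counting |
| north-east | 0.050 M | 0.0600 M | 0.100 M | 10 d | everything together at the start |
| south-west | 0.050 M (in portions, 5, over 4.0 d) | 0.0600 M | 0.100 M | 10 d | first portion at the start, last at 4.0 d |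

* the flask that comes out highest in amount of Sid2, in percent of the Sub charged, or "all alike" when all lie within 1.5 percentage points (south-east / west / north-east / south-west / all alike)
* Sid2 at the end, in percent of the Sub charged, south-east
* Sid2 at the end, in percent of the Sub charged, west
* Sid2 at the end, in percent of the Sub charged, north-east
* Sid2 at the end, in percent of the Sub charged, south-west

- a species is counted by the Sub in it: one Sid2 or Tgt counts as two
- where a step has two of a species, its rate is k times that concentration squared, and two are used at each turn
- run time (south-east): 10 d

    Sub + Sub.Ptn → Sid2 (k1 = 0.445 M⁻¹ h⁻¹)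
    2 Sub → Tgt (k2 = 1.84 M⁻¹ h⁻¹)
    Sub + Ptn2 → Sub.Ptn2 (k3 = 0.0471 M⁻¹ h⁻¹)
    Sub + Ptn → Sub.Ptn (k4 = 2.08 M⁻¹ h⁻¹)
    Ptn → Sid (k5 = 0.196 h⁻¹)

Ptn leaves by two exits, capture by Sub and decay to Sid, a pseudo-first-order race at any moment. With Sub at its full charge, 34.7% of the Ptn lost goes to Sub.Ptn; this is the capture share, capture rate over capture plus decay rate at the c(Sub) of that moment.

The ladder of time scales, in this reckoning of my own, starts with the decay of Ptn, half-life 0.147 d. Next comes the first half-life of Sub by dimerisation alone, 0.226 d, with capture of Sub close by at 0.23 d. The Sub + Ptn2 step, at 6.1 d, is a slow rung, and the feed takes 4.0 d.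

In north-east the share therefore starts at 34.7% and drifts down as c(Sub) falls, so capture stays below 0.0208 M. In south-east, the first half-life of Sub by dimerisation at its full charge lies far below the feed time, and Ptn arrives at a low share. In west, Ptn decays while c(Sub) is still small. In south-west, the first portion gives a share of 9.59%, which is less than in north-east but is there from the start. This reckoning gives the order north-east, then south-west, and no Sid2 percentages.

The forecast names north-east, as “the flask with the most Sub present while Ptn is still alive”, with 13% there, 6% in south-west, 4.4% in south-east and 2.9% in west.

The simulation gives north-east as highest, with 12.4%, against 6.85% in south-west, 2.24% in west and 1.93% in south-east. With 0% of Ptn left in north-east, the Sid there shows 0.0135 M captured, less than the 0.0208 M of the starting share.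

The decay of Ptn is the largest single effect on the gap between north-east and south-east: without that step the gap shrinks from 10 percentage points to 5.1 points. That still exceeds the margin, so even this change leaves north-east ahead of south-east.

The neighbouring flask is north-east with 0.024 M of Ptn. Its Sub charge is the same, so its starting capture share is again 34.7% and its capture stays below 0.00833 M, while the capture of north-east scaled in proportion to this Ptn charge gives an estimate of 0.00539 M. In the neighbouring flask the Sid shows 0.00583 M captured, and its Sid2 ends at 6.33%.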